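**Retrosynthetic overview**
- The route rests on the contiguous array O7a, C7–phenyl, O6, O5 of ring A (carbocycle C3a–C7a; ring B is the lactone O1–C2–C3), which maps atom for atom onto the four carbons of a squarate-derived cyclobutenone.
- The C3=C3a/C6=O quinone methide is the dehydration product of a 3,6-dihydroxy lactone, so the last step is unmasking of O6 (and the pendant phenol) with loss of water.
- Ring B is formed second: the C3–C3a bond and the O1–C2 lactone bond come from phenol 11 and an aryl glyoxylate by ortho-hydroxyalkylation and lactonisation.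
- Ring A is formed first: the C7a–C3a bond arises by electrocyclic ring expansion of a 4-methoxy-4-(1-phenylethenyl)cyclobutenone, itself made from diisopropyl squarate by two organolithium additions and O-methylation.
- The pendant phenol is carried as an isopropyl ether, so the titanium step meets only one free phenol and a single BCl3 operation frees both oxygens while the methyl ether stays.

Key step: step 3

Remark: the target has no stereocentre; compounds 3, 7, 8, 14, 15 and 16 are racemic, and each of their single stereocentres is erased later in the route.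

**Step 1**
Reactants: 1 diisopropyl squarate; 2 phenyllithium
Product: 4 3-isopropoxy-4-phenylcyclobut-3-ene-1,2-dione, via carbinol adduct 3 (not isolated)
Conditions: PhLi (1.05 equiv), THF, −78 °C; aq NH4Cl; crude adduct, conc. HCl (cat.), CH2Cl2, rt
Reagents that add atoms: none
Why: 1,2-addition of the aryllithium to one squarate carbonyl, then acid-catalysed 1,3-carbonyl transposition of the carbinol with loss of isopropanol, is the standard entry to 3-alkoxy-4-arylcyclobutenediones.

**Step 2**
Reactants: 4 3-isopropoxy-4-phenylcyclobut-3-ene-1,2-dione; 5 α-bromostyrene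
Product: 8 3-isopropoxy-4-methoxy-2-phenyl-4-(1-phenylethenyl)cyclobut-2-en-1-one, via 1-phenylvinyllithium 6 (not isolated), via lithium alkoxide 7 (not isolated)
Conditions: 5, t-BuLi (2 equiv), Et2O, −78 °C; then 4, THF, −78 °C; then MeOTf, −78 to 0 °C
Reagents that add atoms: methyl trifluoromethanesulfonate, COS(=O)(=O)C(F)(F)F
Why: bromine–lithium exchange gives the vinyllithium, which should add 1,2 to the ketone-like carbonyl next to the isopropoxy-bearing carbon (the other carbonyl is deactivated as a vinylogous ester), and the tertiary lithium alkoxide is O-methylated in situ by the triflate; the new stereocentre is racemic and is destroyed in step 3.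

**Step 3**
Reactants: 8 3-isopropoxy-4-methoxy-2-phenyl-4-(1-phenylethenyl)cyclobut-2-en-1-one
Product: 11 3-isopropoxy-4-methoxy-2,5-diphenylphenol, via dienylketene 9 (not isolated), via cyclohexadienone 10 (not isolated)
Conditions: p-xylene (degassed, 0.02 M), 138 °C, Ar
Reagents that add atoms: none
Why: Heating should open the strained cyclobutenone by conrotatory 4π electrocyclic cleavage of the C1–C4 bond (the future C7a–C5 pair) to (Z)-dienylketene 9, whose ketene carbon and vinyl CH2 terminus then join in a thermally allowed disrotatory 6π electrocyclisation to dienone 10, and enolisation to phenol 11 makes the sequence irreversible. The closest known reaction type is the Moore rearrangement of squarate-derived 4-alkenyl-4-alkoxy(hydroxy)cyclobutenones to hydroquinones and their monoethers. Ring A is closed by this 6π electrocyclisation, which forms the C7a–C3a bond of a six-membered carbocycle. No stereocentre is formed, and the carbinol centre of 8 becomes the sp2 carbon C5. The step needs torquoselectivity, with the vinyl group turning inward so that it lies cis to the ketene, and this is secured by the strong preference of the donor methoxy group on C4 for outward rotation. The substitution pattern needs no control here because the site of addition in step 2 fixed it: the ketene oxygen becomes the free O7a hydroxyl, the methoxy stays on C5 and the isopropoxy on C6.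

**Step 4**
Reactants: 12 4-hydroxyphenylglyoxylic acid
Product: 13 isopropyl 2-(4-isopropoxyphenyl)-2-oxoacetate
Conditions: 2-bromopropane (4 equiv), K2CO3, DMF, 60 °C
Reagents that add atoms: 2-bromopropane, CC(C)Br
Why: SN2 O-alkylation of both the phenoxide (Williamson ether synthesis) and the carboxylate should proceed cleanly because the α-keto acid cannot enolise.

**Step 5**
Reactants: 11 3-isopropoxy-4-methoxy-2,5-diphenylphenol; 13 isopropyl 2-(4-isopropoxyphenyl)-2-oxoacetate
Product: 15 3-hydroxy-6-isopropoxy-3-(4-isopropoxyphenyl)-5-methoxy-4,7-diphenylbenzofuran-2(3H)-one, via hydroxy ester 14 (not isolated)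
Conditions: TiCl4 (1.1 equiv), CH2Cl2, −30 °C to rt; crude, TsOH·H2O (cat.), PhMe, 80 °C
Reagents that add atoms: none
Why: ortho-selective Friedel–Crafts hydroxyalkylation of the titanium phenoxide by the chelated α-ketoester should take place at C6 of 11, the only free position of ring A (ortho to the hydroxyl, para to the isopropoxy group), and acid-catalysed lactonisation then closes ring B; the C3 stereocentre is racemic and is removed in step 6.

**Step 6**
Reactants: 15 3-hydroxy-6-isopropoxy-3-(4-isopropoxyphenyl)-5-methoxy-4,7-diphenylbenzofuran-2(3H)-one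
Product: 17 3-(4-hydroxyphenyl)-5-methoxy-4,7-diphenylbenzofuran-2,6-dione, via dihydroxy lactone 16 (not isolated)
Conditions: BCl3 (5 equiv), CH2Cl2, −78 to 0 °C; aq HCl, rt
Reagents that add atoms: none
Why: BCl3 cleaves secondary alkyl aryl ethers much faster than methyl ethers, and the freed 6-hydroxy-3-carbinol should lose water by acid-promoted 1,6-elimination through the diaryl-stabilised C3 cation to give the para-quinone methide, leaving no stereocentre.

**Compound list**
1 | diisopropyl squarate (3,4-diisopropoxycyclobut-3-ene-1,2-dione) | CC(C)OC1=C(OC(C)C)C(=O)C1=O | starting material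
2 | phenyllithium | [Li]c1ccccc1 | starting material
3 | 4-hydroxy-2,3-diisopropoxy-4-phenylcyclobut-2-en-1-one (racemic; not isolated) | CC(C)OC1=C(OC(C)C)C(O)(c2ccccc2)C1=O | intermediate
4 | 3-isopropoxy-4-phenylcyclobut-3-ene-1,2-dione | CC(C)OC1=C(c2ccccc2)C(=O)C1=O | intermediate
5 | α-bromostyrene (1-bromo-1-phenylethene) | BrC(=C)c1ccccc1 | starting material
6 | 1-phenylvinyllithium (not isolated) | [Li]C(=C)c1ccccc1 | intermediate
7 | lithium alkoxide of 4-hydroxy-3-isopropoxy-2-phenyl-4-(1-phenylethenyl)cyclobut-2-en-1-one (racemic; not isolated) | [Li]OC1(C(=C)c2ccccc2)C(OC(C)C)=C(c2ccccc2)C1=O | intermediate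
8 | 3-isopropoxy-4-methoxy-2-phenyl-4-(1-phenylethenyl)cyclobut-2-en-1-one (racemic) | COC1(C(=C)c2ccccc2)C(OC(C)C)=C(c2ccccc2)C1=O | intermediate
9 | (3Z)-3-isopropoxy-4-methoxy-2,5-diphenylhexa-1,3,5-trien-1-one (not isolated) | O=C=C(c1ccccc1)/C(OC(C)C)=C(/OC)C(=C)c1ccccc1 | intermediate
10 | 3-isopropoxy-4-methoxy-2,5-diphenylcyclohexa-2,4-dien-1-one (not isolated) | O=C1CC(c2ccccc2)=C(OC)C(OC(C)C)=C1c1ccccc1 | intermediate
11 | 3-isopropoxy-4-methoxy-2,5-diphenylphenol | COc1c(-c2ccccc2)cc(O)c(-c2ccccc2)c1OC(C)C | intermediate
12 | 4-hydroxyphenylglyoxylic acid | O=C(O)C(=O)c1ccc(O)cc1 | starting material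
13 | isopropyl 2-(4-isopropoxyphenyl)-2-oxoacetate | CC(C)OC(=O)C(=O)c1ccc(OC(C)C)cc1 | intermediate
14 | isopropyl 2-hydroxy-2-(2-hydroxy-4-isopropoxy-5-methoxy-3,6-diphenylphenyl)-2-(4-isopropoxyphenyl)acetate (racemic; not isolated) | CC(C)OC(=O)C(O)(c1ccc(OC(C)C)cc1)c1c(O)c(-c2ccccc2)c(OC(C)C)c(OC)c1-c1ccccc1 | intermediate
15 | 3-hydroxy-6-isopropoxy-3-(4-isopropoxyphenyl)-5-methoxy-4,7-diphenylbenzofuran-2(3H)-one (racemic) | O=C1Oc2c(-c3ccccc3)c(OC(C)C)c(OC)c(-c3ccccc3)c2C1(O)c1ccc(OC(C)C)cc1 | intermediate
16 | 3,6-dihydroxy-3-(4-hydroxyphenyl)-5-methoxy-4,7-diphenylbenzofuran-2(3H)-one (racemic; not isolated) | O=C1Oc2c(-c3ccccc3)c(O)c(OC)c(-c3ccccc3)c2C1(O)c1ccc(O)cc1 | intermediate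
17 | 3-(4-hydroxyphenyl)-5-methoxy-4,7-diphenylbenzofuran-2,6-dione | COC1=C(c2ccccc2)C2=C(c3ccc(O)cc3)C(=O)OC2=C(c2ccccc2)C1=O | target

**Step count**
Total steps: 6. Longest linear sequence: 5 steps (steps 1, 2, 3, 5, 6 from diisopropyl squarate); step 4 is a one-step side branch.

**Steps most likely to fail**

Step 5. C–C bond formation at C6 of 11 may be slowed by crowding (the site lies between the hydroxyl and the twisted neighbouring phenyl) and by the low electrophilicity of a p-alkoxyaryl ketone, so that O-acylation, retro-addition or Lewis-acid ether cleavage could overtake it. The fallback sets out from 11 and 13 and comes back at 17. The keto group of 13 is reduced with NaBH4 (iPrOH/THF, −20 °C) to isopropyl 2-hydroxy-2-(4-isopropoxyphenyl)acetate F1. Its p-alkoxybenzylic cation, smaller and far more electrophilic than the ketone, is generated with BF3·OEt2 in CH2Cl2 and should alkylate 11 at C6 with lactonisation to 6-isopropoxy-3-(4-isopropoxyphenyl)-5-methoxy-4,7-diphenylbenzofuran-2(3H)-one F2. BCl3 as in step 6 would give 6-hydroxy-3-(4-hydroxyphenyl)-5-methoxy-4,7-diphenylbenzofuran-2(3H)-one F3, and dehydrogenation of this leuco lactone with DDQ (dioxane, rt) would give 17.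

Step 6. Chemoselectivity of the ether cleavage may be lost: boron held at O6 could also remove the neighbouring C5 methyl group, or the C3 carbinol could be converted into a chloride that does not eliminate cleanly. The fallback sets out from 15 and comes back at 17. All three ethers are cleaved on purpose with BBr3 (CH2Cl2, −78 °C to rt) to give 5-hydroxy-3-(4-hydroxyphenyl)-4,7-diphenylbenzofuran-2,6-dione F4. The methyl group is then put back on O5–H, which as a vinylogous carboxylic acid is far more acidic than the pendant phenol, with one equivalent of Me3SiCHN2 (PhMe/MeOH, 0 °C) to give 17.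

Step 3. At the temperature the methyl ether needs, the ring-opened ketene may be consumed by dimerisation or by adventitious nucleophiles before the crowded 6π closure, in which the α-phenyl of the vinyl group must sit beside the C4 methoxy in the s-cis conformer. The fallback sets out from 4 and comes back at 11. Reagent 6 is added as in step 2 but the alkoxide is quenched with aq NH4Cl to give 4-hydroxy-3-isopropoxy-2-phenyl-4-(1-phenylethenyl)cyclobut-2-en-1-one F5. This free carbinol should rearrange at lower temperature (PhMe, 80–110 °C, Ar) to 3-isopropoxy-2,5-diphenylbenzene-1,4-diol F6. The less hindered hydroxyl (flanked by phenyl and hydrogen) is silylated with TBSCl and imidazole (DMF, 0 °C) to give 4-(tert-butyldimethylsilyloxy)-2-isopropoxy-3,6-diphenylphenol F7. The remaining hindered hydroxyl is methylated (MeI, K2CO3, acetone) to give tert-butyl(3-isopropoxy-4-methoxy-2,5-diphenylphenoxy)dimethylsilane F8, and Bu4NF (THF, 0 °C) would release 11.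

**Further compounds**
F1 | step 5 | isopropyl 2-hydroxy-2-(4-isopropoxyphenyl)acetate (racemic) | CC(C)OC(=O)C(O)c1ccc(OC(C)C)cc1
F2 | step 5 | 6-isopropoxy-3-(4-isopropoxyphenyl)-5-methoxy-4,7-diphenylbenzofuran-2(3H)-one (racemic) | O=C1Oc2c(-c3ccccc3)c(OC(C)C)c(OC)c(-c3ccccc3)c2C1c1ccc(OC(C)C)cc1
F3 | step 5 | 6-hydroxy-3-(4-hydroxyphenyl)-5-methoxy-4,7-diphenylbenzofuran-2(3H)-one (racemic) | O=C1Oc2c(-c3ccccc3)c(O)c(OC)c(-c3ccccc3)c2C1c1ccc(O)cc1
F4 | step 6 | 5-hydroxy-3-(4-hydroxyphenyl)-4,7-diphenylbenzofuran-2,6-dione | OC1=C(c2ccccc2)C2=C(c3ccc(O)cc3)C(=O)OC2=C(c2ccccc2)C1=O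
F5 | step 3 | 4-hydroxy-3-isopropoxy-2-phenyl-4-(1-phenylethenyl)cyclobut-2-en-1-one (racemic) | OC1(C(=C)c2ccccc2)C(OC(C)C)=C(c2ccccc2)C1=O
F6 | step 3 | 3-isopropoxy-2,5-diphenylbenzene-1,4-diol | Oc1cc(-c2ccccc2)c(O)c(OC(C)C)c1-c1ccccc1
F7 | step 3 | 4-(tert-butyldimethylsilyloxy)-2-isopropoxy-3,6-diphenylphenol | CC(C)Oc1c(O)c(-c2ccccc2)cc(O[Si](C)(C)C(C)(C)C)c1-c1ccccc1
F8 | step 3 | tert-butyl(3-isopropoxy-4-methoxy-2,5-diphenylphenoxy)dimethylsilane | COc1c(-c2ccccc2)cc(O[Si](C)(C)C(C)(C)C)c(-c2ccccc2)c1OC(C)C
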